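The readings were computed with constants of no real substance, and the scatter is random.

Read the ratio of target to other capture product at 2.0 min, 1.0 h and 30 h. The meeting was called to forecast these three readings.

| setting | zeta | theta | flask |
|---|---|---|---|
| substrate | 18 mM | 18 mM | 18 mM |
| first nucleophile | 9 mM | 36 mM | 18.0 mM |
| second nucleophile | 9 mM | 9 mM | 9.00 mM |
| remark | run made earlier | run made earlier |  |
| time |  |  | 30 h |

| run | time / h | target / % | other capture product / % |
|---|---|---|---|
| zeta | 5.00 | 13.3 | 22.5 |
| zeta | 10.0 | 14.1 | 22.5 |
| zeta | 15.0 | 13.0 | 21.5 |
| zeta | 20.0 | 14.8 | 21.7 |
| zeta | 25.0 | 12.6 | 23.6 |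
| theta | 2.00 | 33.6 | 15.8 |
| theta | 6.00 | 39.9 | 14.7 |
| theta | 12.0 | 40.0 | 18.2 |
| theta | 15.0 | 37.7 | 18.5 |
| theta | 25.0 | 40.2 | 14.7 |

(standard deviation of a reading: 1 percentage point)

- ratio of target to other capture product at 2.0 min
- ratio of target to other capture product at 1.0 h
- ratio of target to other capture product at 30 h

- the numbers in the tables scatter with a standard deviation of 1 percentage point

Minutes. I reported the plateaus. The zeta run levels near 13.6 % target and 22.4 % other capture product. The theta run, after its first reading, levels near 39.5 % and 16.5 %.

I proposed that both nucleophiles compete for one intermediate. If so, the log of the fraction of first nucleophile left, over the log of the fraction of second nucleophile left, stays constant through a run. Each product counts against its own nucleophile's charge. The zeta run gives 0.534 and the theta run 0.548. I took their mean, s = 0.541, as a reading of this log ratio, the selectivity factor.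

I argued that the large term is the start ratio, s times the ratio of charges, which gives 1.08 for this flask. The small term is depletion, a correction factor (1 − f^s)/(s(1 − f)), where f is the fraction of second nucleophile left. Taking the other capture product midway between the two runs gives f = 61.1 %, so the correction is 1.11. I committed to 1.20 at the end.

The forecast, with a selectivity of 0.55, gave 1.1, 1.17 and 1.22, and said that “the ratio drifts up”. Its end value is higher than mine.

The flask gives 1.03, 1.10 and 1.16, and the forecast held.

    substrate → intermediate (k = 0.0142 min⁻¹)
    first nucleophile + intermediate → target (k = 74.7 M⁻¹ min⁻¹)
    second nucleophile + intermediate → other capture product (k = 145 M⁻¹ min⁻¹)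
    intermediate → solvolysis product (k = 2.67 min⁻¹)

At 30.0 h the flask holds 58.4 % of its second nucleophile, and a run ten times as long leaves the ratio where it is. With that f and s, the correction is 1.12. The flask's own rise from early to end is a factor of 1.13. Watch the second nucleophile left beside the ratio.

The neighbour charged with 72 mM of substrate ends with 6.61 % of its second nucleophile. Its nucleophile charges are those of the flask, so its start ratio is the same. The correction there is 1.52, which takes that start ratio to 1.65. The computed ratio goes from 1.04 to 1.61.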